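Ring C is closed last by forming the C4–C3 bond in an intramolecular crossed benzoin reaction. The feature exploited is the α-ketol of ring C (C4=O next to C3–O) together with the acidic hydrogen at C2: opened at C4–C3, the flavanonol is a dialdehyde whose ring A aldehyde (C4) and aliphatic aldehyde (C3) are joined only through the O1–C2 aryl ether. A chiral triazolylidene turns C4 into an acyl anion; its addition to C3 creates the ring, the ketone and the C3 carbinol, and because C2 epimerises in the precursor the catalyst fixes both stereocentres at once. The dialdehyde comes from iridium-catalysed allylic etherification and alkene cleavage.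

Key step: step 7

Remark: both antipodes of the phosphoramidite ligand (step 5) and of the triazolium salt (step 7) are available; each is specified by the configuration it must deliver, to be confirmed in a pilot run, and 2-methoxyresorcinol and 4-(methoxymethoxy)benzaldehyde are taken as commercial.

Step 1
Reactants: 1 2-methoxybenzene-1,3-diol (2-methoxyresorcinol)
Product: 2 2-methoxy-1,3-bis(methoxymethoxy)benzene
Conditions: MOMCl, i-Pr2NEt, CH2Cl2, 0 °C to rt
Reagents that add atoms: chloromethyl methyl ether COCCl
Why: Williamson-type O-alkylation of both phenols by the α-chloro ether; MOM is chosen because it offers no aryl C–H to the borylation of step 2 and withstands the bases, oxidants and carbene used later.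

Step 2
Reactants: 2 2-methoxy-1,3-bis(methoxymethoxy)benzene
Product: 4 4-methoxy-3,5-bis(methoxymethoxy)phenol, via pinacol arylboronate 3 (not isolated)
Conditions: [Ir(OMe)(cod)]2 (1.5 mol%), 4,4′-di-tert-butyl-2,2′-bipyridine, B2pin2, THF, 80 °C; then aq. NaOH, H2O2, 0 °C to rt
Reagents that add atoms: hydrogen peroxide OO
Why: Iridium-catalysed aromatic C–H borylation is governed by sterics and should take only H-5, the one hydrogen without an ortho substituent, and the basic peroxide oxidation (1,2-shift of aryl from boron to oxygen) then converts the C–B bond into the phenol in the same flask.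

Step 3
Reactants: 4 4-methoxy-3,5-bis(methoxymethoxy)phenol
Product: 6 6-hydroxy-3-methoxy-2,4-bis(methoxymethoxy)benzaldehyde, via ortho-hydroxymethyl phenol 5 (not isolated)
Conditions: MgCl2, Et3N, (CH2O)n, MeCN, reflux
Reagents that add atoms: formaldehyde (as paraformaldehyde) C=O
Why: Magnesium-phenoxide-directed ortho-formylation, in which chelate-controlled hydroxymethylation next to the free OH is followed by Oppenauer-type hydride transfer to a second formaldehyde; the two ortho positions of 4 are equivalent, so one aldehyde results.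

Step 4
Reactants: 7 4-(methoxymethoxy)benzaldehyde
Product: 9 1-[4-(methoxymethoxy)phenyl]prop-2-en-1-yl benzoate (racemic), via bromomagnesium alkoxide 8 (not isolated)
Conditions: CH2=CHMgBr, THF, −78 to 0 °C; then PhCOCl, 0 °C to rt
Reagents that add atoms: vinylmagnesium bromide C=C[Mg]Br; benzoyl chloride O=C(Cl)c1ccccc1
Why: Grignard 1,2-addition to the aldehyde followed by O-acylation of the magnesium alkoxide; the carbinol centre is formed racemic on purpose, since step 5 converts both enantiomers.

Step 5
Reactants: 6 6-hydroxy-3-methoxy-2,4-bis(methoxymethoxy)benzaldehyde; 9 1-[4-(methoxymethoxy)phenyl]prop-2-en-1-yl benzoate (racemic)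
Product: 11 3-methoxy-2,4-bis(methoxymethoxy)-6-{[(1S)-1-[4-(methoxymethoxy)phenyl]prop-2-en-1-yl]oxy}benzaldehyde, via sodium aryloxide 10 (not isolated)
Conditions: NaH, THF, 0 °C; then 9, [Ir(cod)Cl]2 (2 mol%), enantiopure O,O′-(1,1′-binaphthalene-2,2′-diyl) N,N-bis(1-phenylethyl)phosphoramidite (4 mol%, antipode giving the 1S ether), THF, rt to 40 °C
Reagents that add atoms: none
Why: Iridium-catalysed allylic substitution through a π-allyl iridium complex, in which the aryloxide attacks the aryl-bearing terminus (branched selectivity inherent to iridium) and the enantiopure phosphoramidite catalyst should turn the racemic branched benzoate into one enantiomer of the ether (kinetic asymmetric transformation), which sets the centre that becomes C2.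

Step 6
Reactants: 11 3-methoxy-2,4-bis(methoxymethoxy)-6-{[(1S)-1-[4-(methoxymethoxy)phenyl]prop-2-en-1-yl]oxy}benzaldehyde
Product: 13 3-methoxy-2,4-bis(methoxymethoxy)-6-{[(1R)-1-[4-(methoxymethoxy)phenyl]-2-oxoethyl]oxy}benzaldehyde, via vicinal diol 12 (not isolated)
Conditions: OsO4 (2 mol%), NaIO4, 2,6-lutidine, dioxane/H2O, rt; crude 13 used at once
Reagents that add atoms: osmium tetroxide O=[Os](=O)(=O)=O (catalytic carrier of the new oxygen); sodium periodate [Na+].[O-]I(=O)(=O)=O (stoichiometric oxygen source)
Why: Lemieux–Johnson oxidation (catalytic dihydroxylation, then periodate glycol cleavage) attacks the only alkene while lutidine buffering protects the acetals; no new stereocentre is formed, and 13 is used at once because its stereocentre is now α to an aldehyde.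

Step 7
Reactants: 13 3-methoxy-2,4-bis(methoxymethoxy)-6-{[(1R)-1-[4-(methoxymethoxy)phenyl]-2-oxoethyl]oxy}benzaldehyde
Product: 14 (2R,3R)-3-hydroxy-6-methoxy-5,7-bis(methoxymethoxy)-2-[4-(methoxymethoxy)phenyl]-2,3-dihydro-4H-chromen-4-one
Conditions: enantiopure 2-(pentafluorophenyl)-5a,10b-dihydro-4H,6H-indeno[2,1-b][1,2,4]triazolo[4,3-d][1,4]oxazin-2-ium tetrafluoroborate (10 mol%, antipode giving 3R), i-Pr2NEt (20 mol%), toluene, 0 °C to rt
Reagents that add atoms: none
Why: Proposed new method: the triazolylidene released by the amine adds to the ring A aldehyde (C4), proton transfer makes the carbene-bound acyl-anion equivalent, and this attacks the tethered C3 aldehyde, after which the carbene is expelled to leave the C4 ketone and the C3 carbinol. The closest known reaction type is the carbene-catalysed intramolecular crossed benzoin of 2-(2-oxoalkoxy)benzaldehydes (aldehyde onto ketone) giving 3-hydroxychroman-4-ones; new are the aldehyde acceptor and the stereolabile α-aryloxy centre. Ring C closes in the 6-exo-trig mode. C3 is controlled by the catalyst, which must expose the Si face of the C3 aldehyde to give 3R, and C2 is controlled twice: it arrives R from step 5, and since its hydrogen is benzylic, α-oxy and α to the aldehyde, any 2S material formed by enolisation is fed back into the faster, matched closure that places the aryl group and the new C3–O bond trans and equatorial (dynamic kinetic resolution). The step needs C4 and not C3 to become the acyl anion and needs the aryloxide to stay in place: the C3 aldehyde is α,α-disubstituted, which slows formation of its own carbene enol, the benzoin manifold is reversible so that the α-ketol with the ketone conjugated to the oxygen-rich ring A is the thermodynamic sink, and the electron-rich aryloxide, the weak base and the low temperature hold back β-elimination.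

Step 8
Reactants: 14 (2R,3R)-3-hydroxy-6-methoxy-5,7-bis(methoxymethoxy)-2-[4-(methoxymethoxy)phenyl]-2,3-dihydro-4H-chromen-4-one
Product: 15 (2R,3R)-6-methoxy-5,7-bis(methoxymethoxy)-2-[4-(methoxymethoxy)phenyl]-4-oxo-3,4-dihydro-2H-chromen-3-yl acetate
Conditions: Ac2O, pyridine, CH2Cl2, 0 °C
Reagents that add atoms: acetic anhydride CC(=O)OC(C)=O
Why: O-Acylation of the only free hydroxyl (nucleophilic acyl substitution, pyridine as base and catalyst); no bond to C2 or C3 is broken, so the trans configuration is kept.

Step 9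
Reactants: 15 (2R,3R)-6-methoxy-5,7-bis(methoxymethoxy)-2-[4-(methoxymethoxy)phenyl]-4-oxo-3,4-dihydro-2H-chromen-3-yl acetate
Product: 17 (2R,3R)-5,7-dihydroxy-2-(4-hydroxyphenyl)-6-methoxy-4-oxo-3,4-dihydro-2H-chromen-3-yl acetate (6-methoxyaromadendrin 3-O-acetate), via tris(trimethylsilyl) ether 16 (not isolated)
Conditions: Me3SiOTf, 2,2′-bipyridyl, CH2Cl2, 0 °C to rt; then H2O
Reagents that add atoms: none
Why: Silyl-triflate/bipyridyl cleavage of aryl MOM acetals, in which each aryl oxygen leaves as its trimethylsilyl ether while the methoxymethyl cation is trapped as an N-alkylbipyridinium salt and water then frees the phenols, so no protic acid or free formaldehyde meets the acetate, C2 or the nucleophilic C8.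

Compound list
1 | 2-methoxybenzene-1,3-diol (2-methoxyresorcinol) | COc1c(O)cccc1O | starting material
2 | 2-methoxy-1,3-bis(methoxymethoxy)benzene | COCOc1cccc(OCOC)c1OC | intermediate
3 | 2-[4-methoxy-3,5-bis(methoxymethoxy)phenyl]-4,4,5,5-tetramethyl-1,3,2-dioxaborolane | COCOc1cc(cc(OCOC)c1OC)B1OC(C)(C)C(C)(C)O1 | intermediate (not isolated)
4 | 4-methoxy-3,5-bis(methoxymethoxy)phenol | COCOc1cc(O)cc(OCOC)c1OC | intermediate
5 | 2-(hydroxymethyl)-4-methoxy-3,5-bis(methoxymethoxy)phenol (present as its magnesium salt) | OCc1c(O)cc(OCOC)c(OC)c1OCOC | intermediate (not isolated)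
6 | 6-hydroxy-3-methoxy-2,4-bis(methoxymethoxy)benzaldehyde | O=Cc1c(O)cc(OCOC)c(OC)c1OCOC | intermediate
7 | 4-(methoxymethoxy)benzaldehyde | COCOc1ccc(C=O)cc1 | starting material
8 | bromomagnesium 1-[4-(methoxymethoxy)phenyl]prop-2-en-1-olate (racemic) | C=CC(O[Mg]Br)c1ccc(OCOC)cc1 | intermediate (not isolated)
9 | 1-[4-(methoxymethoxy)phenyl]prop-2-en-1-yl benzoate (racemic) | C=CC(OC(=O)c1ccccc1)c1ccc(OCOC)cc1 | intermediate
10 | sodium 2-formyl-4-methoxy-3,5-bis(methoxymethoxy)phenolate | [Na+].[O-]c1cc(OCOC)c(OC)c(OCOC)c1C=O | intermediate (not isolated)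
11 | 3-methoxy-2,4-bis(methoxymethoxy)-6-{[(1S)-1-[4-(methoxymethoxy)phenyl]prop-2-en-1-yl]oxy}benzaldehyde | C=C[C@@H](c1ccc(OCOC)cc1)Oc1cc(OCOC)c(OC)c(OCOC)c1C=O | intermediate
12 | 6-{[(1R)-2,3-dihydroxy-1-[4-(methoxymethoxy)phenyl]propyl]oxy}-3-methoxy-2,4-bis(methoxymethoxy)benzaldehyde (both epimers at the secondary carbinol) | OCC(O)[C@@H](c1ccc(OCOC)cc1)Oc1cc(OCOC)c(OC)c(OCOC)c1C=O | intermediate (not isolated)
13 | 3-methoxy-2,4-bis(methoxymethoxy)-6-{[(1R)-1-[4-(methoxymethoxy)phenyl]-2-oxoethyl]oxy}benzaldehyde | O=C[C@@H](c1ccc(OCOC)cc1)Oc1cc(OCOC)c(OC)c(OCOC)c1C=O | intermediate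
14 | (2R,3R)-3-hydroxy-6-methoxy-5,7-bis(methoxymethoxy)-2-[4-(methoxymethoxy)phenyl]-2,3-dihydro-4H-chromen-4-one | COc1c(OCOC)cc2c(c1OCOC)C(=O)[C@H](O)[C@@H](c1ccc(OCOC)cc1)O2 | intermediate
15 | (2R,3R)-6-methoxy-5,7-bis(methoxymethoxy)-2-[4-(methoxymethoxy)phenyl]-4-oxo-3,4-dihydro-2H-chromen-3-yl acetate | COc1c(OCOC)cc2c(c1OCOC)C(=O)[C@H](OC(C)=O)[C@@H](c1ccc(OCOC)cc1)O2 | intermediate
16 | (2R,3R)-6-methoxy-4-oxo-5,7-bis(trimethylsilyloxy)-2-[4-(trimethylsilyloxy)phenyl]-3,4-dihydro-2H-chromen-3-yl acetate | COc1c(O[Si](C)(C)C)cc2c(c1O[Si](C)(C)C)C(=O)[C@H](OC(C)=O)[C@@H](c1ccc(O[Si](C)(C)C)cc1)O2 | intermediate (not isolated)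
17 | (2R,3R)-5,7-dihydroxy-2-(4-hydroxyphenyl)-6-methoxy-4-oxo-3,4-dihydro-2H-chromen-3-yl acetate (6-methoxyaromadendrin 3-O-acetate) | COc1c(O)cc2c(c1O)C(=O)[C@H](OC(C)=O)[C@@H](c1ccc(O)cc1)O2 | target

Total step count: 9 steps.
Longest linear sequence: 8 steps (steps 1, 2, 3, 5, 6, 7, 8, 9, from 2-methoxyresorcinol); the ring B branch is one step (step 4) before the union in step 5.

Steps most likely to fail

Step 7 (proposed new method). Several processes may go wrong. The C3 aldehyde instead of C4 may take the acyl-anion role. A carbene adduct of the C3 aldehyde may expel the ring A aryloxide (internal redox to an aryl ester). The C2 enolate may add reversibly to the C4 aldehyde (dihydrobenzofuran aldol). Facial selectivity at C3 may be poor, or the amine may open ring C of the product by elimination of the aryloxide. The fallback uses only known reactions, sets out from 11 and comes back to the route at 14. Wittig methylenation of the aldehyde of 11 (Ph3P=CH2, THF, 0 °C) should give the diene 2-ethenyl-4-methoxy-3,5-bis(methoxymethoxy)-1-{[(1S)-1-[4-(methoxymethoxy)phenyl]prop-2-en-1-yl]oxy}benzene F1. Ring-closing metathesis (second-generation Grubbs catalyst RuCl2(=CHPh)(PCy3)(H2IMes), CH2Cl2, 40 °C) then makes the C3–C4 link as an alkene in (2S)-6-methoxy-5,7-bis(methoxymethoxy)-2-[4-(methoxymethoxy)phenyl]-2H-chromene F2. Dihydroxylation (OsO4 cat., N-methylmorpholine N-oxide, acetone/H2O) from the face opposite the 2-aryl group should give the 2,3-trans-3,4-cis diol (2R,3S,4S)-6-methoxy-5,7-bis(methoxymethoxy)-2-[4-(methoxymethoxy)phenyl]-3,4-dihydro-2H-chromene-3,4-diol F3. Selective oxidation of the doubly activated benzylic C4 hydroxyl (MnO2, CH2Cl2, rt) returns 14. In this sequence C2 is never α to a carbonyl group before ring closure, so the configuration set in step 5 is kept.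

Step 5. The ortho-formyl aryloxide may chelate and slow the iridium catalyst, attack may leak to the linear terminus, or the conversion of the racemic benzoate into one enantiomer may be incomplete. The fallback sets out from 6 and 7 and comes back at 11. Addition of CH2=CHMgBr to 7 with aqueous work-up gives racemic 1-[4-(methoxymethoxy)phenyl]prop-2-en-1-ol F4. Mitsunobu etherification of the acidic phenol 6 with it (PPh3, diisopropyl azodicarboxylate, toluene, 0 °C) gives 11 as its racemate, 3-methoxy-2,4-bis(methoxymethoxy)-6-{[1-[4-(methoxymethoxy)phenyl]prop-2-en-1-yl]oxy}benzaldehyde F5, which enters step 6. The configuration at C2 is then left entirely to the dynamic kinetic resolution of step 7, which the lability of 13 allows.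

Step 9. The 3-O-acetyl group may be partly lost, the cleavage of the 5-O-acetal beside the carbonyl may stay incomplete, or the methoxymethyl cation may be captured by the nucleophilic C8 of ring A. The fallback changes the order of events, sets out from 14 and comes back at 17. The three acetals are removed first (HCl, MeOH, 40 °C; the methylene unit is trapped by the solvent) to give (2R,3R)-3,5,7-trihydroxy-2-(4-hydroxyphenyl)-6-methoxy-2,3-dihydro-4H-chromen-4-one F6. Peracetylation (Ac2O, pyridine, rt) gives (2R,3R)-2-[4-(acetyloxy)phenyl]-6-methoxy-4-oxo-3,4-dihydro-2H-chromene-3,5,7-triyl triacetate F7. Chemoselective cleavage of the three aryl acetates beside the alkyl acetate (NH4OAc, aqueous MeOH, rt) then gives 17.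

Further compounds
F1 | step 7 | 2-ethenyl-4-methoxy-3,5-bis(methoxymethoxy)-1-{[(1S)-1-[4-(methoxymethoxy)phenyl]prop-2-en-1-yl]oxy}benzene | C=C[C@@H](c1ccc(OCOC)cc1)Oc1cc(OCOC)c(OC)c(OCOC)c1C=C
F2 | step 7 | (2S)-6-methoxy-5,7-bis(methoxymethoxy)-2-[4-(methoxymethoxy)phenyl]-2H-chromene | COc1c(OCOC)cc2c(c1OCOC)C=C[C@@H](c1ccc(OCOC)cc1)O2
F3 | step 7 | (2R,3S,4S)-6-methoxy-5,7-bis(methoxymethoxy)-2-[4-(methoxymethoxy)phenyl]-3,4-dihydro-2H-chromene-3,4-diol | COc1c(OCOC)cc2c(c1OCOC)[C@H](O)[C@H](O)[C@@H](c1ccc(OCOC)cc1)O2
F4 | step 5 | 1-[4-(methoxymethoxy)phenyl]prop-2-en-1-ol (racemic) | C=CC(O)c1ccc(OCOC)cc1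
F5 | step 5 | 3-methoxy-2,4-bis(methoxymethoxy)-6-{[1-[4-(methoxymethoxy)phenyl]prop-2-en-1-yl]oxy}benzaldehyde (racemate of 11) | C=CC(Oc1cc(OCOC)c(OC)c(OCOC)c1C=O)c1ccc(OCOC)cc1
F6 | step 9 | (2R,3R)-3,5,7-trihydroxy-2-(4-hydroxyphenyl)-6-methoxy-2,3-dihydro-4H-chromen-4-one | COc1c(O)cc2c(c1O)C(=O)[C@H](O)[C@@H](c1ccc(O)cc1)O2
F7 | step 9 | (2R,3R)-2-[4-(acetyloxy)phenyl]-6-methoxy-4-oxo-3,4-dihydro-2H-chromene-3,5,7-triyl triacetate | COc1c(OC(C)=O)cc2c(c1OC(C)=O)C(=O)[C@H](OC(C)=O)[C@@H](c1ccc(OC(C)=O)cc1)O2
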